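C1 (ketone) and C6 (lactone carbinol) sit 1,6 across the ten-membered ring, so the germacrane is redrawn as a decalin in which C1 and C6 are the fusion carbons, ring A holds C2–C5 with the cis C4=C5 alkene and ring B holds C7–C10. Scission of the C1–C6 bond of the cis-4a,8a-diol with Pb(OAc)4 merges ring A and ring B into the cyclodecene and delivers the C1 ketone and the Z-enone carbonyl at C6 in one operation, while C7, C8 and C10, set earlier on a chair cyclohexane made by phenol dearomatisation, stay untouched. The precursor is a cis-fused octalin-4a,8a-diol bearing the C7 alkenyl group, C8 OPMB and C10 methyl/OTBS.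

Key step: step 19

Remark: germacrane numbering is used for every ring carbon from compound 2 onward (C1 = carbonyl carbon of 2, C8 = ketal carbon, C10 = methyl-bearing carbon); the face of ring B that carries the C7 alkenyl group is called the upper face.
Assumption: C1 and C6 end as carbonyl carbons, so their glycol configuration is free; the cis-glycol with both hydroxyls on the upper face is built because every carbon nucleophile then enters anti to axial C–O bonds and ring A is not syn-axial to the C10 silyloxy group. The silyl groups are TBDPS (C12) and TBS (C10), and the (S)-BINAP catalyst is assumed to keep the facial sense known for cyclohex-2-enone.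

**Route**

Step 1
Reactants: 1 4-methoxy-2-methylphenol
Product: 2 4,4-dimethoxy-2-methylcyclohexa-2,5-dien-1-one
Conditions: PhI(OAc)2 (1.1 equiv), MeOH, 0 °C to rt
Reagents that add atoms: methanol, CO
Why: Oxidative dearomatisation in which trivalent iodine activates the phenol and methanol is trapped at the para carbon, giving the quinone monoketal that already holds the C1 carbonyl, the masked C8 ketone and the C10 methyl group.

Step 2
Reactants: 3 2-bromoprop-2-en-1-ol
Product: 4 [(2-bromoprop-2-en-1-yl)oxy](tert-butyl)diphenylsilane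
Conditions: TBDPSCl, imidazole, CH2Cl2, 0 °C to rt
Reagents that add atoms: tert-butyl(chloro)diphenylsilane, CC(C)(C)[Si](Cl)(c1ccccc1)c1ccccc1
Why: Silyl ether formation on the primary allylic alcohol, TBDPS being chosen because it has to survive the acidic ketal exchanges of steps 7 and 13.

Step 3
Reactants: 4 silyl-protected bromoalkene
Product: 6 alkenyl pinacol boronate, via alkenyllithium 5 (not isolated)
Conditions: t-BuLi (2.1 equiv), Et2O, −78 °C; then i-PrOBpin, −78 °C to rt
Reagents that add atoms: 2-isopropoxy-4,4,5,5-tetramethyl-1,3,2-dioxaborolane, CC(C)OB1OC(C)(C)C(C)(C)O1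
Why: Bromine–lithium exchange on the vinyl bromide followed by borylation of the alkenyllithium gives the bench-stable 1,1-disubstituted alkenylboronate needed for step 4.

Step 4
Reactants: 2 quinone monoketal; 6 alkenyl pinacol boronate
Product: 7 (5S)-5-[3-(tert-butyldiphenylsilyloxy)prop-1-en-2-yl]-4,4-dimethoxy-2-methylcyclohex-2-en-1-one
Conditions: [RhCl(cod)]2 (2.5 mol%), (S)-BINAP (6 mol%), KOH (0.5 equiv), dioxane/H2O 10:1, 40 °C
Reagents that add atoms: none
Why: Hayashi–Miyaura asymmetric conjugate addition in which the alkenyl group passes from boron to monovalent rhodium and inserts only the α-unsubstituted C6=C7 enone (the C10 methyl deactivates the other one), the (S)-BINAP complex being expected to select the same enone face as with cyclohex-2-enone and so to set C7 as (S).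

Step 5
Reactants: 7 conjugate adduct
Product: 9 C6-hydroxy enone (hydroxyl trans to the C7 alkenyl group), via potassium enolate 8 (not isolated)
Conditions: KN(SiMe3)2, THF, −78 °C; then 2-(phenylsulfonyl)-3-phenyloxaziridine, −78 °C
Reagents that add atoms: 2-(benzenesulfonyl)-3-phenyloxaziridine, O=S(=O)(c1ccccc1)N1OC1c1ccccc1
Why: Davis enolate hydroxylation, C6 being the only enolisable position and the oxaziridine being expected to approach the planar enolate anti to the neighbouring C7 alkenyl group, which places the C6 hydroxyl trans to it.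

Step 6
Reactants: 9 C6-hydroxy enone
Product: 10 C1/C6 cis-diol (C1 allylic alcohol)
Conditions: Zn(BH4)2, Et2O, −30 °C
Reagents that add atoms: none
Why: Chelation-controlled 1,2-reduction of an α-hydroxy enone in which hydride should attack the zinc chelate from the side of the axial C6–H, giving the C1 alcohol cis to the C6 hydroxyl; both carbinols are temporary and serve to fuse a dioxolane onto the lower face.

Step 7
Reactants: 10 C1/C6 cis-diol
Product: 12 C1/C6 acetonide C8 enone, via acetonide ketal 11 (not isolated)
Conditions: 2,2-dimethoxypropane, PPTS (cat.), acetone, rt; then H2O, rt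
Reagents that add atoms: 2,2-dimethoxypropane, COC(C)(C)OC; water, O
Why: Acid-catalysed ketal exchange in which the cis-diol closes the five-membered isopropylidene acetal and the allylic dimethyl ketal, which ionises far more readily than the dioxolane, is then hydrolysed by the added water to the C8 enone.

Step 8
Reactants: 12 acetonide enone
Product: 13 C9/C10 epoxy ketone (epoxide on the upper face)
Conditions: t-BuOOH, DBU, CH2Cl2, 0 °C
Reagents that add atoms: tert-butyl hydroperoxide, CC(C)(C)OO
Why: Weitz–Scheffer nucleophilic epoxidation in which the peroxide anion should add to C10 axially on the upper face, anti to the pseudoaxial C1–O bond and away from the cis-fused dioxolane, so that the new C10–O bond is cis to the C7 alkenyl group as in the target.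

Step 9
Reactants: 13 epoxy ketone
Product: 14 C10 tertiary β-hydroxy ketone
Conditions: SmI2 (2.2 equiv), THF/MeOH, −78 °C
Reagents that add atoms: none
Why: Reductive opening of an α,β-epoxy ketone by divalent samarium, the ketyl expelling the α C9–O bond and methanol protonating the enolate at low temperature, which leaves the C10 carbinol with its configuration unchanged.

Step 10
Reactants: 14 β-hydroxy ketone
Product: 15 C8/C10 anti-diol
Conditions: Me4NBH(OAc)3, MeCN/AcOH 1:1, −30 °C
Reagents that add atoms: none
Why: Evans–Saksena hydroxyl-directed reduction in which the axial C10 hydroxyl binds the triacetoxyborohydride and delivers hydride to the upper face of C8, giving the equatorial C8 alcohol anti to the C10 oxygen and trans to the C7 alkenyl group.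

Step 11
Reactants: 15 C8/C10 diol
Product: 16 C8 PMB ether
Conditions: NaH, PMBCl, Bu4NI (cat.), THF/DMF, 0 °C to rt
Reagents that add atoms: 4-methoxybenzyl chloride, COc1ccc(CCl)cc1
Why: Williamson etherification in which the secondary C8 alkoxide is benzylated while the hindered tertiary C10 hydroxyl stays free.

Step 12
Reactants: 16 C8 PMB ether
Product: 17 C10 TBS ether
Conditions: TBSOTf, 2,6-lutidine, CH2Cl2, 0 °C to rt
Reagents that add atoms: tert-butyldimethylsilyl trifluoromethanesulfonate, CC(C)(C)[Si](C)(C)OS(=O)(=O)C(F)(F)F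
Why: Silylation of the tertiary C10 alcohol with the silyl triflate, giving an ether that later keeps the C1/C10 glycol from the oxidant and, being axial on the upper face, shields that face of C6 in step 15.

Step 13
Reactants: 17 acetonide
Product: 18 C1/C6 cis-diol (two secondary hydroxyls)
Conditions: PPTS, MeOH, 40 °C
Reagents that add atoms: none
Why: Acid-catalysed transketalisation to methanol releases the C1/C6 diol, while primary TBDPS, tertiary TBS and PMB ethers are stable to these conditions.

Step 14
Reactants: 18 C1/C6 diol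
Product: 19 C6 ketone with free C1 hydroxyl
Conditions: IBX (1.1 equiv), DMSO, rt
Reagents that add atoms: none
Why: Site-selective alcohol oxidation by pentavalent iodine, which turns 1,2-diols into α-ketols without C–C cleavage and should take the equatorial C6 hydroxyl before the axial C1 hydroxyl that is neopentylic to the quaternary C10 silyloxy carbon.

Step 15
Reactants: 19 C6 ketone; 20 vinylmagnesium bromide
Product: 21 C6 vinyl carbinol
Conditions: LaCl3·2LiCl, THF, −78 °C
Reagents that add atoms: none
Why: Lanthanum-promoted Grignard 1,2-addition in which axial attack on the upper face of C6 is blocked by the syn-axial C10 silyloxy group, so the vinyl group should enter equatorially from the lower face and leave the tertiary C6 hydroxyl axial on the upper face.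

Step 16
Reactants: 21 C6 vinyl carbinol
Product: 22 C1 ketone with tertiary C6 hydroxyl
Conditions: Dess–Martin periodinane, CH2Cl2, 0 °C to rt
Reagents that add atoms: none
Why: Dess–Martin oxidation of the remaining secondary C1 alcohol, the tertiary C6 alcohol being inert and the new ketone having no enolisable α-hydrogen.

Step 17
Reactants: 22 C1 ketone; 23 4-bromo-2-methylbut-1-ene
Product: 25 C1/C6 cis-diol triene, via Grignard reagent 24 (not isolated)
Conditions: Mg, THF, rt; then LaCl3·2LiCl, 22, THF, −78 to 0 °C
Reagents that add atoms: none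
Why: Lanthanum-promoted Grignard addition to a non-enolisable ketone whose two flanking carbons carry axial C–O bonds on the upper face, so the alkyl group should add axially from the lower face (Felkin–Anh, anti to both C–O bonds), which puts the C1 hydroxyl cis to the C6 hydroxyl and both alkenyl arms on the lower face.

Step 18
Reactants: 25 diol triene
Product: 26 cis-fused octalin-4a,8a-diol (key-step precursor)
Conditions: second-generation Grubbs catalyst RuCl2(=CHPh)(PCy3)(H2IMes) (5 mol%), CH2Cl2, 40 °C
Reagents that add atoms: none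
Why: Ring-closing metathesis between the C6 vinyl group and the 1,1-disubstituted alkene of the C1 side chain closes ring A as a cyclohexene with the necessarily cis C4=C5 double bond, the hindered C11 methylene having no partner with which it could close a reasonable ring.

Step 19
Reactants: 26 cis-fused octalin-4a,8a-diol
Product: 27 ten-membered (Z)-2-ene-1,6-dione
Conditions: Pb(OAc)4 (1.1 equiv), NaHCO3, CH2Cl2, −20 to 0 °C
Reagents that add atoms: none
Why: Criegee glycol scission, in which the cis-glycol forms a cyclic diester of tetravalent lead that collapses by a two-electron shift, breaking C1–C6 and giving two carbonyl groups and divalent lead as Pb(OAc)2. The closest known reaction is the cleavage of cis-decalin-4a,8a-diols to cyclodecane-1,6-diones by the same reagent. The ten-membered ring is not formed by a cyclisation but by fragmentation of the bond shared by ring A and ring B, so no exo or endo mode applies and no entropic penalty is paid. No stereocentre is created: the cis double bond of ring A becomes the Z-C4=C5 enone, and C7, C8 and C10 are spectators. The step needs site selectivity and configurational integrity at C7; the first is secured because the C10 and C8 oxygens are capped so that no other free glycol exists, the second by the hydrogencarbonate buffer, the low temperature and the immediate use of 27 in step 20.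

Step 20
Reactants: 27 enedione
Product: 28 (6R) allylic alcohol
Conditions: NaBH4, CeCl3·7H2O, MeOH, −78 °C
Reagents that add atoms: none
Why: Luche reduction, in which cerium-activated borohydride reduces the conjugated C6 carbonyl 1,2 and faster than the C1 ketone flanked by the quaternary silyloxy carbon, hydride being expected to come from the ring periphery anti to the C7–C8 bond with C7–H turned toward C5 (Felkin–Anh), which gives the (6R) alcohol with O6 cis to C11 as the lactone requires.

Step 21
Reactants: 28 allylic alcohol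
Product: 29 C6/C10/C12 triol
Conditions: HF·pyridine, pyridine, THF, 0 to 40 °C
Reagents that add atoms: none
Why: Fluoride-mediated cleavage of both silyl ethers (primary TBDPS and tertiary TBS) in buffered HF·pyridine, which is not basic enough to trigger α-ketol rearrangement and leaves the PMB ether in place.

Step 22
Reactants: 29 triol
Product: 32 cis-fused α-methylene lactone (C8 PMB ether), via hydroxy enal 30 (not isolated), via lactol 31 (not isolated)
Conditions: TEMPO (cat.), PhI(OAc)2 (2.5 equiv), CH2Cl2, rt
Reagents that add atoms: none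
Why: Oxoammonium (TEMPO) oxidation with PhI(OAc)2 as terminal oxidant, in which the primary allylic C12 alcohol is oxidised to the enal, the cis-disposed C6 hydroxyl closes the five-membered lactol and this is oxidised on to the α-methylene-γ-butyrolactone, only the 6,12-lactone being possible because C8 is still an ether and the C10 alcohol is tertiary.

Step 23
Reactants: 32 lactone PMB ether
Product: 33 C8 alcohol
Conditions: DDQ, CH2Cl2/pH 7 buffer, 0 °C
Reagents that add atoms: none
Why: Oxidative PMB cleavage by DDQ through the benzylic oxocarbenium ion, which is hydrolysed by the buffer, the lactone, the ketone and the tertiary alcohol being inert.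

Step 24
Reactants: 33 C8 alcohol; 34 (E)-2-methylbut-2-enoyl chloride
Product: 35 target CNP0345906.4
Conditions: Et3N, DMAP (cat.), CH2Cl2, 0 °C to rt
Reagents that add atoms: none
Why: DMAP-catalysed acylation by the acid chloride, in which only the secondary C8 hydroxyl reacts because the tertiary C10 hydroxyl is unreactive under these conditions, the thermodynamically favoured E geometry of the tigloyl group being retained.

**Compound list**

1 | 4-methoxy-2-methylphenol | Cc1cc(OC)ccc1O | starting material
2 | 4,4-dimethoxy-2-methylcyclohexa-2,5-dien-1-one | COC1(OC)C=CC(=O)C(C)=C1 | intermediate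
3 | 2-bromoprop-2-en-1-ol | OCC(Br)=C | starting material
4 | [(2-bromoprop-2-en-1-yl)oxy](tert-butyl)diphenylsilane | CC(C)(C)[Si](c1ccccc1)(c1ccccc1)OCC(Br)=C | intermediate
5 | [3-(tert-butyldiphenylsilyloxy)prop-1-en-2-yl]lithium | [Li]C(=C)CO[Si](c1ccccc1)(c1ccccc1)C(C)(C)C | intermediate
6 | tert-butyl(diphenyl){[2-(4,4,5,5-tetramethyl-1,3,2-dioxaborolan-2-yl)prop-2-en-1-yl]oxy}silane | CC(C)(C)[Si](c1ccccc1)(c1ccccc1)OCC(=C)B1OC(C)(C)C(C)(C)O1 | intermediate
7 | (5S)-5-[3-(tert-butyldiphenylsilyloxy)prop-1-en-2-yl]-4,4-dimethoxy-2-methylcyclohex-2-en-1-one | CC(C)(C)[Si](c1ccccc1)(c1ccccc1)OCC(=C)[C@@H]1CC(=O)C(C)=CC1(OC)OC | intermediate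
8 | potassium C1/C6 enolate of 7 | CC(C)(C)[Si](c1ccccc1)(c1ccccc1)OCC(=C)[C@@H]1C=C(O[K])C(C)=CC1(OC)OC | intermediate
9 | 6-hydroxy derivative of 7, hydroxyl trans to the alkenyl group | CC(C)(C)[Si](c1ccccc1)(c1ccccc1)OCC(=C)[C@@H]1[C@@H](O)C(=O)C(C)=CC1(OC)OC | intermediate
10 | cyclohex-2-ene-1,6-diol from 9, C1–OH cis to C6–OH, both trans to the alkenyl group | CC(C)(C)[Si](c1ccccc1)(c1ccccc1)OCC(=C)[C@@H]1[C@@H](O)[C@@H](O)C(C)=CC1(OC)OC | intermediate
11 | C1/C6 acetonide of 10, C8 dimethyl ketal intact | CC(C)(C)[Si](c1ccccc1)(c1ccccc1)OCC(=C)[C@@H]1[C@H]2OC(C)(C)O[C@H]2C(C)=CC1(OC)OC | intermediate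
12 | C1/C6 acetonide (lower face), C8 ketone, C9=C10 enone, C7 alkenyl on the upper face | CC(C)(C)[Si](c1ccccc1)(c1ccccc1)OCC(=C)[C@H]1C(=O)C=C(C)[C@@H]2OC(C)(C)O[C@H]12 | intermediate
13 | C9/C10 epoxide of 12, epoxide oxygen on the upper face | CC(C)(C)[Si](c1ccccc1)(c1ccccc1)OCC(=C)[C@H]1C(=O)[C@H]3O[C@@]3(C)[C@@H]2OC(C)(C)O[C@H]12 | intermediate
14 | C8 ketone with tertiary C10 hydroxyl on the upper face (methyl lower face) | CC(C)(C)[Si](c1ccccc1)(c1ccccc1)OCC(=C)[C@H]1C(=O)C[C@@](C)(O)[C@@H]2OC(C)(C)O[C@H]12 | intermediate
15 | C8/C10 anti-diol, C8–OH on the lower face, trans to the C7 alkenyl group | CC(C)(C)[Si](c1ccccc1)(c1ccccc1)OCC(=C)[C@H]1[C@H](O)C[C@@](C)(O)[C@@H]2OC(C)(C)O[C@H]12 | intermediate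
16 | C8 4-methoxybenzyl ether of 15 | CC(C)(C)[Si](c1ccccc1)(c1ccccc1)OCC(=C)[C@H]1[C@H](OCc3ccc(OC)cc3)C[C@@](C)(O)[C@@H]2OC(C)(C)O[C@H]12 | intermediate
17 | C10 tert-butyldimethylsilyl ether of 16 | CC(C)(C)[Si](c1ccccc1)(c1ccccc1)OCC(=C)[C@H]1[C@H](OCc3ccc(OC)cc3)C[C@@](C)(O[Si](C)(C)C(C)(C)C)[C@@H]2OC(C)(C)O[C@H]12 | intermediate
18 | C1/C6 cis-diol (both hydroxyls on the lower face; C1–OH axial, C6–OH equatorial), C8 OPMB, C10 OTBS | CC(C)(C)[Si](c1ccccc1)(c1ccccc1)OCC(=C)[C@H]1[C@H](OCc2ccc(OC)cc2)C[C@@](C)(O[Si](C)(C)C(C)(C)C)[C@H](O)[C@@H]1O | intermediate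
19 | C6 ketone, C1 hydroxyl on the lower face | CC(C)(C)[Si](c1ccccc1)(c1ccccc1)OCC(=C)[C@H]1[C@H](OCc2ccc(OC)cc2)C[C@@](C)(O[Si](C)(C)C(C)(C)C)[C@H](O)C1=O | intermediate
20 | vinylmagnesium bromide | C=C[Mg]Br | starting material
21 | C6 tertiary carbinol, hydroxyl on the upper face and vinyl on the lower face; C1 secondary hydroxyl on the lower face | CC(C)(C)[Si](c1ccccc1)(c1ccccc1)OCC(=C)[C@H]1[C@H](OCc2ccc(OC)cc2)C[C@@](C)(O[Si](C)(C)C(C)(C)C)[C@H](O)[C@]1(O)C=C | intermediate
22 | C1 ketone, C6 vinyl carbinol (hydroxyl on the upper face) | CC(C)(C)[Si](c1ccccc1)(c1ccccc1)OCC(=C)[C@H]1[C@H](OCc2ccc(OC)cc2)C[C@@](C)(O[Si](C)(C)C(C)(C)C)C(=O)[C@]1(O)C=C | intermediate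
23 | 4-bromo-2-methylbut-1-ene | C=C(C)CCBr | starting material
24 | (3-methylbut-3-en-1-yl)magnesium bromide | C=C(C)CC[Mg]Br | intermediate
25 | C1/C6 cis-diol (both hydroxyls on the upper face), C1 3-methylbut-3-enyl and C6 vinyl on the lower face | CC(C)(C)[Si](c1ccccc1)(c1ccccc1)OCC(=C)[C@H]1[C@H](OCc2ccc(OC)cc2)C[C@@](C)(O[Si](C)(C)C(C)(C)C)[C@](O)(CCC(C)=C)[C@]1(O)C=C | intermediate
26 | cis-fused C1,C6-dihydroxy octalin (hydroxyls on the upper face, ring A on the lower face) with C7 alkenyl, C8 OPMB, C10 methyl/OTBS | CC(C)(C)[Si](c1ccccc1)(c1ccccc1)OCC(=C)[C@@H]1[C@@]2(O)C=C(C)CC[C@@]2(O)[C@](C)(O[Si](C)(C)C(C)(C)C)C[C@H]1OCc1ccc(OC)cc1 | intermediate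
27 | ten-membered (Z)-2-ene-1,6-dione (C1 ketone, C6 enone carbonyl) with C7, C8, C10 in place | CC(C)(C)[Si](c1ccccc1)(c1ccccc1)OCC(=C)[C@@H]1C(=O)/C=C(/C)CCC(=O)[C@](C)(O[Si](C)(C)C(C)(C)C)C[C@H]1OCc1ccc(OC)cc1 | intermediate
28 | (6R) allylic alcohol from 27, C1 ketone intact | CC(C)(C)[Si](c1ccccc1)(c1ccccc1)OCC(=C)[C@@H]1[C@H](O)/C=C(/C)CCC(=O)[C@](C)(O[Si](C)(C)C(C)(C)C)C[C@H]1OCc1ccc(OC)cc1 | intermediate
29 | C6, C10, C12 triol with C8 OPMB | OCC(=C)[C@@H]1[C@H](O)/C=C(/C)CCC(=O)[C@](C)(O)C[C@H]1OCc1ccc(OC)cc1 | intermediate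
30 | C12 enal of 29 | O=CC(=C)[C@@H]1[C@H](O)/C=C(/C)CCC(=O)[C@](C)(O)C[C@H]1OCc1ccc(OC)cc1 | intermediate
31 | 6,12-lactol (configuration at C12 not defined) | C=C1C(O)O[C@@H]2/C=C(/C)CCC(=O)[C@](C)(O)C[C@@H](OCc3ccc(OC)cc3)[C@H]12 | intermediate
32 | cis-fused 6,12-α-methylene lactone, C8 OPMB, C10 OH | C=C1C(=O)O[C@@H]2/C=C(/C)CCC(=O)[C@](C)(O)C[C@@H](OCc3ccc(OC)cc3)[C@H]12 | intermediate
33 | 8,10-dihydroxy lactone | C=C1C(=O)O[C@@H]2/C=C(/C)CCC(=O)[C@](C)(O)C[C@@H](O)[C@H]12 | intermediate
34 | (E)-2-methylbut-2-enoyl chloride (tigloyl chloride) | C/C=C(\C)C(=O)Cl | starting material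
35 | CNP0345906.4, (6R,7S,8R,10R)-10-hydroxy-1-oxo-8-tigloyloxygermacra-4Z,11(13)-dien-12,6-olide | C=C1C(=O)O[C@@H]2/C=C(/C)CCC(=O)[C@](C)(O)C[C@@H](OC(=O)/C(C)=C/C)[C@H]12 | target

**Step count and risks**

Total step count: 24. Longest linear sequence: 23 steps (3 → 4 → 6 → 7 → … → 35; from 1 it is 22 steps).

Steps most likely to fail:

Step 19. The crowded ditertiary glycol may esterify slowly, so that tetravalent lead attacks the alkenes. The acetic acid and lead salts may also epimerise C7 or expel the C8 ether from the β-alkoxy ketone before 27 is reduced. The fallback sets out from 26 and returns at 28. The glycol would be cut by a Malaprade scission with NaIO4 on wet silica gel in CH2Cl2, which goes through a cyclic periodate ester, sets free no acid and leaves alkenes and the PMB ether alone. The silica would be filtered off and the filtrate reduced at once under the conditions of step 20, so that 27 is never isolated and no compound outside the list is made (F0).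

Step 14. Site selectivity may be lost, with oxidation also at the C1 hydroxyl or at both hydroxyls. The fallback replaces kinetic selectivity by protecting-group differentiation, sets out from 18 and returns at 19. Kinetic acetylation of the less hindered equatorial C6 hydroxyl (AcCl, 2,4,6-collidine, CH2Cl2, −78 °C) would give the C6 acetate F1. Silylation of the remaining axial C1 hydroxyl (TESOTf, 2,6-lutidine) would give the C1 triethylsilyl ether F2. Reductive removal of the acetate (i-Bu2AlH, CH2Cl2, −78 °C) would give the C6 alcohol F3, and Dess–Martin oxidation the C6 ketone F4. Buffered HF·pyridine (THF, 0 °C), which cleaves the secondary TES ether but not the tertiary TBS or primary TBDPS ether, would then return 19.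

Step 20. Facial selectivity may be poor or reversed, hydride being delivered to the other face of the C6 carbonyl. The fallback replaces substrate-controlled hydride delivery by invertive substitution, sets out from 27 and returns at 28. The (6S) alcohol F5 from the reduction would be inverted by Mitsunobu esterification (4-nitrobenzoic acid, PPh3, diisopropyl azodicarboxylate, THF, 0 °C) to the (6R) 4-nitrobenzoate F6. Methanolysis (K2CO3, MeOH, 0 °C) would return 28.

Further compounds

F0 | step 19 | none | none
F1 | step 14 | C6 acetate of diol 18 | CC(C)(C)[Si](c1ccccc1)(c1ccccc1)OCC(=C)[C@H]1[C@H](OCc2ccc(OC)cc2)C[C@@](C)(O[Si](C)(C)C(C)(C)C)[C@H](O)[C@@H]1OC(C)=O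
F2 | step 14 | C6 acetate C1 triethylsilyl ether | CC(C)(C)[Si](c1ccccc1)(c1ccccc1)OCC(=C)[C@H]1[C@H](OCc2ccc(OC)cc2)C[C@@](C)(O[Si](C)(C)C(C)(C)C)[C@H](O[Si](CC)(CC)CC)[C@@H]1OC(C)=O
F3 | step 14 | C1 triethylsilyl ether with free C6 hydroxyl | CC(C)(C)[Si](c1ccccc1)(c1ccccc1)OCC(=C)[C@H]1[C@H](OCc2ccc(OC)cc2)C[C@@](C)(O[Si](C)(C)C(C)(C)C)[C@H](O[Si](CC)(CC)CC)[C@@H]1O
F4 | step 14 | C6 ketone C1 triethylsilyl ether | CC(C)(C)[Si](c1ccccc1)(c1ccccc1)OCC(=C)[C@H]1[C@H](OCc2ccc(OC)cc2)C[C@@](C)(O[Si](C)(C)C(C)(C)C)[C@H](O[Si](CC)(CC)CC)C1=O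
F5 | step 20 | (6S) epimer of alcohol 28 | CC(C)(C)[Si](c1ccccc1)(c1ccccc1)OCC(=C)[C@@H]1[C@@H](O)/C=C(/C)CCC(=O)[C@](C)(O[Si](C)(C)C(C)(C)C)C[C@H]1OCc1ccc(OC)cc1
F6 | step 20 | (6R) 4-nitrobenzoate of 28 | CC(C)(C)[Si](c1ccccc1)(c1ccccc1)OCC(=C)[C@@H]1[C@H](OC(=O)c2ccc(cc2)[N+](=O)[O-])/C=C(/C)CCC(=O)[C@](C)(O[Si](C)(C)C(C)(C)C)C[C@H]1OCc1ccc(OC)cc1
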